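**Retrosynthetic overview**
1. Target 16, 1-(3,5-dihydroxyphenyl)henicosan-2-one, is taken back to its dimethyl ether 15 and then to the dioxolane 14 (BBr3 demethylation, ketal hydrolysis).
2. Feature used: on the benzene ring the side-chain carbon C-1' and the oxygenated C-5' are meta, like C-6 (alkyl) and C-4 (OMe) of a 2-pyrone. C-4', C-5', C-6' and C-1' are therefore pyrone C-3 to C-6, and only C-2' and the oxygenated C-3' are missing.
3. Key disconnection: bonds C-1'–C-2' and C-3'–C-4', by [4+2] addition of 1,1-dimethoxyethene 11 across C-6/C-3 of pyrone 10, then loss of CO2 and methanol. The benzene ring is the only ring of the target and the only ring built.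
4. Pyrone 10 is cut at the CH2–C(=O) bond: acylation of the 6-methyl anion of commercial 4-methoxy-6-methyl-2-pyrone 5 with the Weinreb amide 4 of icosanoic acid 1, then ketalization.

Key step: step 4

Remark on the chemistry: the target has no stereocentre. The chiral transient intermediates 7 and 12 form as racemates and lose their stereocentres within the same step.

**Step 1**
Reactants: 1 icosanoic acid; 2 N,O-dimethylhydroxylamine hydrochloride
Product: 4 N-methoxy-N-methylicosanamide, via icosanoyl imidazolide 3 (not isolated)
Conditions: CDI (1.2 equiv), THF, 40 °C; then MeNH(OMe)·HCl (1.5 equiv), 40 °C → rt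
Reagents that add atoms: N,O-dimethylhydroxylamine hydrochloride (2), CNOC.Cl
Why: Activation of the acid as its acyl imidazolide followed by aminolysis is the standard Weinreb amide synthesis, with the liberated imidazole serving as the base.

**Step 2**
Reactants: 5 4-methoxy-6-methyl-2H-pyran-2-one; 4 N-methoxy-N-methylicosanamide
Product: 8 4-methoxy-6-(2-oxohenicosyl)-2H-pyran-2-one, via lithiomethylpyrone 6 (not isolated), via tetrahedral lithium adduct 7 (not isolated)
Conditions: LiN(iPr)2 (1.6 equiv), 5 (1.6 equiv), THF, −78 °C; then 4 (1.0 equiv) in THF, −78 → 0 °C; 1 M HCl, 0 °C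
Reagents that add atoms: none
Why: LiN(iPr)2 removes a proton from the 6-methyl group to give the extended enolate, which should react at its exocyclic carbon with the amide in a vinylogous Claisen-type acylation (Weinreb ketone synthesis), the N-methoxy chelate 7 holding the tetrahedral state until the acid quench so that the acidic product methylene cannot quench unreacted anion.

**Step 3**
Reactants: 8 4-methoxy-6-(2-oxohenicosyl)-2H-pyran-2-one; 9 ethylene glycol
Product: 10 4-methoxy-6-[(2-nonadecyl-1,3-dioxolan-2-yl)methyl]-2H-pyran-2-one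
Conditions: ethylene glycol (10 equiv), p-TsOH·H2O (0.1 equiv), toluene, reflux, Dean–Stark
Reagents that add atoms: ethylene glycol (9), OCCO
Why: Acid-catalysed ketalization with azeotropic removal of water should occur at the unhindered ketone, which is far more electrophilic than the lactone carbonyl or the vinylogous-ester carbon C-4 of the pyrone.

**Step 4**
Reactants: 10 4-methoxy-6-[(2-nonadecyl-1,3-dioxolan-2-yl)methyl]-2H-pyran-2-one; 11 1,1-dimethoxyethene
Product: 14 2-[(3,5-dimethoxyphenyl)methyl]-2-nonadecyl-1,3-dioxolane, via bridged bicyclic lactone 12 (not isolated), via trimethoxycyclohexadiene 13 (not isolated)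
Conditions: 11 (15 equiv), K2CO3 (0.1 equiv, acid scavenger), toluene, sealed tube, 160 °C
Reagents that add atoms: 1,1-dimethoxyethene (11), C=C(OC)OC
Why: Proposed new method: the nucleophilic CH2 of the ketene acetal should attack the electrophilic δ-carbon C-6 of the pyrone while the developing dimethoxycarbenium carbon is captured by the nucleophilic α-carbon C-3, an asynchronous inverse-electron-demand [4+2] cycloaddition giving bridged lactone 12, which loses CO2 by retro-[4+2] to diene 13 and then methanol by 1,2-elimination, both losses being irreversible and so draining an unfavourable first equilibrium. The closest known reaction type is the inverse-demand Diels–Alder reaction of acceptor-substituted 2-pyrones (3- or 5-alkoxycarbonyl, 3-bromo) with 1,1-dimethoxyethene followed by loss of CO2 and methanol; what is new is a 4-alkoxy-2-pyrone with no acceptor, whose higher LUMO is to be offset by temperature, excess ketene acetal and acid-free conditions. The benzene ring is closed by intermolecular [4+2] cycloaddition (pyrone C-3 to C-6 plus the two ketene acetal carbons) followed by cycloreversion, not by cyclization of a chain. No stereocentre is set: the bridgehead centres of 12 form as a racemate and disappear on aromatization. The selectivity needed is regiochemical, CH2 to C-6 and acetal carbon to C-3, since the reverse orientation would place the new methoxy group para to the old one; it is secured by the matched polarization of diene (C-6 electrophilic, C-3 nucleophilic) and dienophile. The dioxolane removes the acidic keto-methylene that would otherwise protonate the ketene acetal.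

**Step 5**
Reactants: 14 2-[(3,5-dimethoxyphenyl)methyl]-2-nonadecyl-1,3-dioxolane
Product: 15 1-(3,5-dimethoxyphenyl)henicosan-2-one
Conditions: 2 M HCl, THF, 45 °C
Reagents that add atoms: water, O
Why: Aqueous acid hydrolysis of the dioxolane should free the ketone while the aryl methyl ethers are inert.

**Step 6**
Reactants: 15 1-(3,5-dimethoxyphenyl)henicosan-2-one
Product: 16 1-(3,5-dihydroxyphenyl)henicosan-2-one
Conditions: BBr3 (5 equiv), CH2Cl2, −78 °C → rt; then H2O, 0 °C
Reagents that add atoms: none
Why: BBr3 demethylation of aryl methyl ethers (boron coordinates the ether oxygen, bromide attacks the methyl group) should free both phenols, with excess reagent covering the equivalent bound by the ketone, which is released on aqueous work-up.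

**Compound list**
1 | icosanoic acid | CCCCCCCCCCCCCCCCCCCC(=O)O | starting material
2 | N,O-dimethylhydroxylamine hydrochloride | CNOC.Cl | starting material
3 | 1-(1H-imidazol-1-yl)icosan-1-one (icosanoyl imidazolide) | CCCCCCCCCCCCCCCCCCCC(=O)n1ccnc1 | intermediate
4 | N-methoxy-N-methylicosanamide | CCCCCCCCCCCCCCCCCCCC(=O)N(C)OC | intermediate
5 | 4-methoxy-6-methyl-2H-pyran-2-one | COC1=CC(=O)OC(C)=C1 | starting material
6 | [(4-methoxy-2-oxo-2H-pyran-6-yl)methyl]lithium | [Li]CC1=CC(OC)=CC(=O)O1 | intermediate
7 | lithium 2-[methoxy(methyl)amino]-1-(4-methoxy-2-oxo-2H-pyran-6-yl)henicosan-2-olate (racemic) | CCCCCCCCCCCCCCCCCCCC([O-])(N(C)OC)CC1=CC(OC)=CC(=O)O1.[Li+] | intermediate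
8 | 4-methoxy-6-(2-oxohenicosyl)-2H-pyran-2-one | CCCCCCCCCCCCCCCCCCCC(=O)CC1=CC(OC)=CC(=O)O1 | intermediate
9 | ethylene glycol | OCCO | starting material
10 | 4-methoxy-6-[(2-nonadecyl-1,3-dioxolan-2-yl)methyl]-2H-pyran-2-one | COC1=CC(=O)OC(CC2(CCCCCCCCCCCCCCCCCCC)OCCO2)=C1 | intermediate
11 | 1,1-dimethoxyethene | C=C(OC)OC | starting material
12 | 5,8,8-trimethoxy-1-[(2-nonadecyl-1,3-dioxolan-2-yl)methyl]-2-oxabicyclo[2.2.2]oct-5-en-3-one (racemic, relative configuration fixed by the bicycle) | O=C1OC2(CC3(CCCCCCCCCCCCCCCCCCC)OCCO3)CC(OC)(OC)C1C(OC)=C2 | intermediate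
13 | 2-nonadecyl-2-[(3,5,5-trimethoxycyclohexa-1,3-dien-1-yl)methyl]-1,3-dioxolane | COC1=CC(OC)(OC)CC(CC2(CCCCCCCCCCCCCCCCCCC)OCCO2)=C1 | intermediate
14 | 2-[(3,5-dimethoxyphenyl)methyl]-2-nonadecyl-1,3-dioxolane | COc1cc(OC)cc(CC2(CCCCCCCCCCCCCCCCCCC)OCCO2)c1 | intermediate
15 | 1-(3,5-dimethoxyphenyl)henicosan-2-one | CCCCCCCCCCCCCCCCCCCC(=O)Cc1cc(OC)cc(OC)c1 | intermediate
16 | 1-(3,5-dihydroxyphenyl)henicosan-2-one | CCCCCCCCCCCCCCCCCCCC(=O)Cc1cc(O)cc(O)c1 | target

**Totals**
Total step count: 6. Longest linear sequence: 6 steps (1 → 4 → 8 → 10 → 14 → 15 → 16).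

**Steps most likely to fail**

1. Step 4 (new method). The donor methoxy group at C-4 may slow the cycloaddition so much that thermal oligomerization of the ketene acetal takes over. Conjugate attack at C-4 or C-6 without ring closure, leading to substitution or lactone opening, could also outrun arene formation. The fallback uses known chemistry only; it leaves the route at Weinreb amide 4 and returns at ketone 15. Commercial 3,5-dimethoxybenzyl chloride (COc1cc(OC)cc(CCl)c1) would be converted with Mg turnings in THF at 0 °C, by slow addition to limit Wurtz coupling, into (3,5-dimethoxyphenyl)methylmagnesium chloride F1. This Grignard reagent should add once to 4 (THF, 0 °C) in a Weinreb ketone synthesis, and 1 M HCl work-up should release 15. Step 6 then follows unchanged.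

2. Step 2. The acylation may stay incomplete because the delocalized anion is a weak nucleophile toward an amide and the long-chain amide may precipitate at −78 °C. Competing ring lithiation at C-3, or collapse of adduct 7 with proton transfer from 8 to unreacted 6, would have the same effect. The fallback replaces acylation by aldol addition and oxidation; it leaves at 4 and 5 and returns at 8. Amide 4 would be reduced with LiAlH4 (THF, 0 °C) to icosanal F2. Anion 6 (from 5, LiN(iPr)2, THF, −78 °C) should add to this much more electrophilic aldehyde to give racemic 6-(2-hydroxyhenicosyl)-4-methoxy-2H-pyran-2-one F3. Oxidation with Dess–Martin periodinane (CH2Cl2, NaHCO3, rt) should then give 8.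

3. Step 3. Ketalization of the enolizable ketone may be slow, and under protic acid the ring methoxy group may exchange with the glycol or the keto-pyrone may degrade. The fallback carries the ketone as a dithiolane; it leaves at 8 and returns at 15. Ethane-1,2-dithiol and BF3·OEt2 (CH2Cl2, 0 °C → rt) should give 4-methoxy-6-[(2-nonadecyl-1,3-dithiolan-2-yl)methyl]-2H-pyran-2-one F4. Heated with 11 as in step 4, F4 should pass through the bridged lactone 5,8,8-trimethoxy-1-[(2-nonadecyl-1,3-dithiolan-2-yl)methyl]-2-oxabicyclo[2.2.2]oct-5-en-3-one F5 and the diene 2-nonadecyl-2-[(3,5,5-trimethoxycyclohexa-1,3-dien-1-yl)methyl]-1,3-dithiolane F6 to 2-[(3,5-dimethoxyphenyl)methyl]-2-nonadecyl-1,3-dithiolane F7. Alkylative hydrolysis (MeI, CaCO3, aqueous MeCN, 50 °C), which leaves the electron-rich arene untouched, should give 15.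

**Further compounds**
F1 | step 4 | (3,5-dimethoxyphenyl)methylmagnesium chloride | COc1cc(OC)cc(C[Mg]Cl)c1
F2 | step 2 | icosanal | CCCCCCCCCCCCCCCCCCCC=O
F3 | step 2 | 6-(2-hydroxyhenicosyl)-4-methoxy-2H-pyran-2-one (racemic) | CCCCCCCCCCCCCCCCCCCC(O)CC1=CC(OC)=CC(=O)O1
F4 | step 3 | 4-methoxy-6-[(2-nonadecyl-1,3-dithiolan-2-yl)methyl]-2H-pyran-2-one | COC1=CC(=O)OC(CC2(CCCCCCCCCCCCCCCCCCC)SCCS2)=C1
F5 | step 3 | 5,8,8-trimethoxy-1-[(2-nonadecyl-1,3-dithiolan-2-yl)methyl]-2-oxabicyclo[2.2.2]oct-5-en-3-one (racemic) | O=C1OC2(CC3(CCCCCCCCCCCCCCCCCCC)SCCS3)CC(OC)(OC)C1C(OC)=C2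
F6 | step 3 | 2-nonadecyl-2-[(3,5,5-trimethoxycyclohexa-1,3-dien-1-yl)methyl]-1,3-dithiolane | COC1=CC(OC)(OC)CC(CC2(CCCCCCCCCCCCCCCCCCC)SCCS2)=C1
F7 | step 3 | 2-[(3,5-dimethoxyphenyl)methyl]-2-nonadecyl-1,3-dithiolane | COc1cc(OC)cc(CC2(CCCCCCCCCCCCCCCCCCC)SCCS2)c1
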